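## Structural features

The target is a germacranolide whose ten-membered carbocycle (C1–C10) is spanned by an ether oxygen between C1 and C5. This creates a cis-2,6-disubstituted tetrahydropyran (O, C1, C2, C3, C4, C5) and an eight-membered oxacycle (O, C1, C10, C9, C8, C7, C6, C5) that share the C1–O–C5 unit, an 11-oxabicyclo[5.3.1]undecene. C4 carries a spiro-epoxide (C15 and its oxygen), an α-methylene-γ-butyrolactone is trans-fused across C6–C7 (C6–O–C12, C11=C13), C8 bears a methacrylate, and the ring-cis C9=C10 alkene bears the C14 aldehyde. There are six stereocentres: C4, C5, C6, C7 and C8 are contiguous, and C1 is tied to C5 through the ether bridge. The relationships are C1/C5 cis on the tetrahydropyran, epoxide oxygen trans to C6, C5–O/C6–O syn, C6/C7 trans on the lactone and C6–O/C8–O anti. Fragile groups are the three Michael acceptors (enal, α-methylene lactone, methacrylate), the 2,2-disubstituted epoxide, the allylic C8 ester, and the 12,6-lactone, which can migrate to O8 whenever a C8 alkoxide is free. The real difficulty is closing a medium ring across a cis-tetrahydropyran while setting five contiguous stereocentres that carry four differently functionalised oxygens (on C4, C5, C6, C8). The key step exploits the fact that the tetrahydropyran has its only extra oxygen on C4, next to the ring carbon C5. That 3-oxopyran pattern is the oxidation-level signature of a furan (C1–C4) bearing a carbinol at C5, so the ring can be drawn from a flat aromatic precursor with one stereocentre.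

## Logic of the disconnections

39 ⇒ 38 ⇒ 37 ⇒ 36. The C8–O acyl bond is cut first, then the C14 aldehyde is taken back to the alcohol and both free hydroxyls to silyl ethers. The methacrylate would compete in metathesis and in enolate chemistry, and the enal is the most electrophilic group, so both must come last. The gain is that 36 carries only robust silyl ethers. The demand is a desilylation that spares epoxide and lactone, an oxidation of 37 that takes the primary allylic alcohol and leaves the C8 carbinol, and an acylation of 38 mild enough to avoid lactone migration.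

36 ⇒ 32. The C11=C13 bond is cut. The exocyclic methylene is a Michael acceptor and a metathesis partner, so it is added after ring closure. 32 is a plain saturated lactone. The forward step needs clean enolisation at C11, which is the only acidic site.

32 ⇒ 31. The C9=C10 bond is cut. It is the only C=C in the ring, its ring-cis geometry is enforced by the eight-membered oxacycle, and both termini come from simple terminal alkenes. The bicycle opens to a monocyclic tetrahydropyran with two arms. The demand is a medium-ring closure that forms a trisubstituted alkene from a 1,1-disubstituted partner.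

31 ⇒ 29 (through 30). The O6–C12 lactone bond is cut. Closing the lactone while O8 is silylated and O6 is released from an ester fixes the regiochemistry (12,6 and not 12,8). The gain is an open-chain triad. The demand is that the freed C6 alkoxide attacks a hindered ester faster than silicon migrates.

29 ⇒ 28 ⇒ 27. The O8–Si bond and then the C8–H bond are cut, taking the C8 carbinol back to a ketone. Hydride delivered from the C6 oxygen sets the 6,8-anti relationship and leaves O6 acylated and O8 free, which tells the two oxygens apart. The demand is that intramolecular hydride transfer outruns conjugate addition to the vinyl ketone.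

27 ⇒ 26 ⇒ 25 ⇒ 23. The C8–C9 bond is cut so that C9 arrives as a vinyl nucleophile on a C8 acyl group, and the acyl group is traced back through the acid to the auxiliary-bound form. The demand is single addition in the presence of a free C6 hydroxyl, an ester and the epoxide.

23 ⇒ 17 + 21, and 21 ⇒ 18 + 19. The C6–C7 bond is cut. An aldol sets C6 and C7 together and is the most convergent cut of the southern half, separating the tetrahydropyran from a four-carbon succinate unit (C7, C8, C11, C12). The demand is that the auxiliary overrides the intrinsic preference of 17 for the C5–O/C6–O anti product, and that no Lewis acid strong enough to open the epoxide is present.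

17 ⇒ 16 ⇒ 15 ⇒ 14. C6 is taken back to the silyl-protected alcohol, then the C4–C15 and C15–O bonds of the epoxide are cut to the C4 ketone. The ketone is what the ring expansion delivers, and it must be consumed before C6 becomes a carbonyl, otherwise C5 would sit between two carbonyls. The demand is axial attack at C4 and no enolisation towards C5.

14 ⇒ 13 ⇒ 12. The C2–H/C3–H bonds (enone saturation) and the C1–H bond (hemiketal reduction) are cut. C1 is set by axial hydride delivery to an oxocarbenium ion under control of C5. The demand is 1,2-hydride capture at C1 and a 1,4-reduction that spares C9=C10.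

12 ⇒ 10 (through 11). The C1–O bond is cut and the pyranone is folded back into a furan. This is the strategic simplification: C1–C5 with the correct oxygen pattern come from an aromatic ring with one stereocentre. The demand is oxidation of the furan without diversion through the conjugated C9=C10 alkene or the silyl ethers.

10 ⇒ 9. The C5–H bond is cut. The carbinol comes from the ketone by asymmetric transfer hydrogenation, and this single centre later controls C1 and C4. The demand is the (R) sense.

9 ⇒ 4 + 7, and 7 ⇒ 6 ⇒ 5. The C4–C5 bond is cut. The free furan α-position is metalated and acylated by an amide that stops at the ketone. The demand is deprotonation without addition to the conjugated alkene.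

4 ⇒ 3 ⇒ 1 + 2. The O–Si bond and then the C1–C10 bond are cut, giving an sp2–sp2 cross-coupling of two commercial partners.

## Other disconnections considered

Alternative 1: The cut is the C8–C9 bond. In the forward sense the (Z)-iodoalkene aldehyde A2 would be closed with CrCl2 and catalytic NiCl2 (Nozaki–Hiyama–Kishi), the C9 alkenylchromium adding to the C8 aldehyde to give the tricyclic C8 carbinol A1.
- In its favour: the trisubstituted C9=C10 alkene and its geometry are fixed before closure, the reaction is chemoselective for aldehydes, and the C8 hydroxyl emerges ready for acylation. On alkene geometry, and on avoiding metathesis of a 1,1-disubstituted alkene, it is the equal or the better of the chosen plan.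
- Against it: C8 would be set during a medium-ring closure with no reliable model, whereas the chosen plan sets it by a directed hydride transfer. A2 is a β-acyloxy aldehyde with an acidic C7–H and would be prone to epimerisation and elimination. A1 still has C14 as a methyl group and C4 as a methylene, so a late allylic oxidation and a chemo- and face-selective epoxidation among three alkenes would remain.
- Comparison: structurally it says nothing about how the cis-tetrahydropyran is made, so it is complementary to the furan ring expansion, not a replacement. Mechanistically it is a polar carbonyl addition in place of a metathesis. In step economy the closure is equal, but the end game should be longer by the oxidation-state corrections.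

Alternative 2: The cut is the C5–O ether bond together with the O–C12 lactone bond. In the forward sense camphorsulfonic acid would make the C1 hydroxyl of the ten-membered epoxy alcohol A4 open the cis C5–C6 epoxide at C5 with inversion, and the released C6 hydroxyl would close on the methyl ester to give the tricyclic ether lactone A3.
- In its favour: two rings and the C5 configuration would come from one stereospecific operation. For the number of steps after the carbocycle exists it is better than the chosen plan.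
- Against it: all the difficulty moves into A4, a ten-membered ring with five stereocentres, a cis alkene and a cis epoxide, which is not simpler than the target. Attack at C5 versus C6 depends on the ring conformation. C5 is allylic to the C4 methylene, so acid could ionise it and erode the inversion. The spiro-epoxide would again have to be installed late and selectively.
- Comparison: both plans form a C–O bond of the tetrahydropyran, at C5 here and at C1 in the chosen plan. The chosen plan does so on a small acyclic system where 6-exo closure is the only option, which is mechanistically safer. Overall step economy should favour the chosen plan once the synthesis of A4 is counted.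

Alternative 3: The cut is the C1–C2 bond, with C4–C9 reconnected. In the forward sense KH with 18-crown-6 would ionise the bridged vinyl carbinol A6 and the anionic oxy-Cope shift would give the oxa-bridged cyclodecenone A5.
- In its favour: the tetrahydropyran and the ten-membered ring would form in one pericyclic step driven by alkoxide acceleration and relief of the bridged bicycle, the ring-cis C9=C10 geometry follows from the cyclic transition state, and no metathesis is needed. It delivers the C4 ketone, the same handle for the sulfonium ylide as in the chosen plan, so on that point it is equal. It builds two rings where the chosen key step builds one, so it is better on that count.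
- Against it: A6 has six stereocentres including a quaternary carbinol on a bridged bicycle, and its synthesis should be as long as the rest of the route. The C4 alkoxide sits next to the C5–O bond and 1,3 to the C8 silyl ether, so fragmentation and silyl migration could compete under KH. The product enolate could equilibrate towards C5 and expel the C6 ether. The lactone carbons are still at the alcohol level behind two benzyl-type ethers.
- Comparison: structurally it is the most ambitious ring construction of the four. Mechanistically it needs strongly basic conditions on a densely oxygenated substrate, against a buffered oxidation in the chosen plan. Step economy is better at the key step and worse before and after it.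

Key step: step 7

Remark on the chemistry: the hemiketal carbon of 12 (and both acetal carbons of 11) are configurationally labile; the SMILES of 12 shows the anomer expected to prevail (axial hydroxyl), and step 8 converges both anomers.

Remark on the chemistry: the carbinol of 10 must be (R) to map onto C5 of the target, which requires the (R,R) enantiomer of the TsDPEN ligand in step 6.

Remark on the chemistry: metal alkoxides or chelates that are only the salt form of a product and are protonated on work-up are not counted as separate intermediates.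

Names use TBS = tert-butyldimethylsilyl and TBDPS = tert-butyldiphenylsilyl. Tricyclic compounds are named with germacrane numbering (ring C1–C10, lactone carbons C11–C13, C14 on C10, C15 on C4).

## Route

Step 1
Reactants: 1 furan-2-boronic acid; 2 2-bromoprop-2-en-1-ol
Product: 3 2-(furan-2-yl)prop-2-en-1-ol
Conditions: Pd(PPh3)4 (3 mol %), Na2CO3, DME/H2O, 80 °C
Reagents that add atoms: none
Why: Suzuki–Miyaura coupling; zerovalent palladium inserts readily into the vinyl C–Br bond and the free allylic alcohol is tolerated. A modest excess of 1 offsets protodeboronation of the furylboronic acid.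

Step 2
Reactants: 3 2-(furan-2-yl)prop-2-en-1-ol
Product: 4 tert-butyl{[2-(furan-2-yl)prop-2-en-1-yl]oxy}diphenylsilane
Conditions: TBDPSCl, imidazole, CH2Cl2, 0 °C to rt
Reagents that add atoms: tert-butyl(chloro)diphenylsilane, CC(C)(C)[Si](Cl)(c1ccccc1)c1ccccc1
Why: Silylation of a primary allylic alcohol. The TBDPS group is chosen for C14–O because it must outlast the acid of steps 7 and 8 and the selective cleavage of the TBS ether in step 11.

Step 3
Reactants: 5 ethyl glycolate
Product: 6 ethyl 2-[(tert-butyldimethylsilyl)oxy]acetate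
Conditions: TBSCl, imidazole, CH2Cl2, 0 °C to rt
Reagents that add atoms: tert-butyl(chloro)dimethylsilane, CC(C)(C)[Si](C)(C)Cl
Why: Routine silylation of a primary alcohol. TBS on C6–O is the silyl group that will later be removed in the presence of TBDPS.

Step 4
Reactants: 6 ethyl 2-[(tert-butyldimethylsilyl)oxy]acetate
Product: 7 2-[(tert-butyldimethylsilyl)oxy]-N-methoxy-N-methylacetamide
Conditions: MeNHOMe·HCl, i-PrMgCl, THF, −20 to 0 °C
Reagents that add atoms: N,O-dimethylhydroxylamine hydrochloride, CNOC.Cl
Why: Weinreb amide formation by aminolysis of the ester with the chloromagnesium amide made in the flask. The silyl ether is inert to the Grignard base at this temperature.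

Step 5
Reactants: 4 tert-butyl{[2-(furan-2-yl)prop-2-en-1-yl]oxy}diphenylsilane; 7 2-[(tert-butyldimethylsilyl)oxy]-N-methoxy-N-methylacetamide
Product: 9 2-[(TBS)oxy]-1-{5-[3-[(TBDPS)oxy]prop-1-en-2-yl]furan-2-yl}ethan-1-one, via 5-lithiofuran 8 (not isolated)
Conditions: lithium 2,2,6,6-tetramethylpiperidide (from the amine and n-BuLi), THF, −78 to −30 °C; then 7, −78 to 0 °C; aq. NH4Cl
Reagents that add atoms: lithium 2,2,6,6-tetramethylpiperidide, [Li]N1C(C)(C)CCCC1(C)C (its lithium stays in 8 only)
Why: Deprotonation of the free furan α-position followed by Weinreb ketone synthesis. The hindered amide base is chosen so that the alkene conjugated with the furan is not attacked by an alkyllithium, and the chelated tetrahedral adduct prevents a second addition.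

Step 6
Reactants: 9 2-[(TBS)oxy]-1-{5-[3-[(TBDPS)oxy]prop-1-en-2-yl]furan-2-yl}ethan-1-one
Product: 10 (1R)-2-[(TBS)oxy]-1-{5-[3-[(TBDPS)oxy]prop-1-en-2-yl]furan-2-yl}ethan-1-ol
Conditions: RuCl(p-cymene)[(R,R)-TsDPEN] (1 mol %), HCO2H/Et3N (5:2), CH2Cl2, rt
Reagents that add atoms: none
Why: Noyori asymmetric transfer hydrogenation of a heteroaryl ketone. The furan ring takes the place of the aryl group under the arene ligand, so the (R,R) ligand should deliver hydride to give the (R) carbinol (furyl outranks CH2OSi, so the descriptor follows the 1-arylethanol series). The isolated alkene and the silyl ethers are not touched.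

Step 7
Reactants: 10 (1R)-2-[(TBS)oxy]-1-{5-[3-[(TBDPS)oxy]prop-1-en-2-yl]furan-2-yl}ethan-1-ol
Product: 12 (2R,6R)-2-{[(TBS)oxy]methyl}-6-{3-[(TBDPS)oxy]prop-1-en-2-yl}-6-hydroxy-2H-pyran-3(6H)-one, via 2,5-dimethoxy-2,5-dihydrofuran 11 (not isolated)
Conditions: graphite anode, platinum cathode, undivided cell, constant current (about 2.2 F/mol), LiClO4, 2,6-lutidine, MeOH, −20 °C; then dilute aq. H2SO4, THF, 0 °C
Reagents that add atoms: water, O (the C1 hydroxyl oxygen of 12); methanol, CO (its atoms stay in 11 only)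
Why: The electron-rich 2,5-disubstituted furan is the group of lowest oxidation potential, so at the graphite anode it loses two electrons in succession and each cationic stage is captured by methanol at a ring α-carbon (C4 and C1), giving 11 (Clauson-Kaas-type anodic methoxylation). Dilute acid hydrolyses both mixed ketals to the cis-1,4-enedione, whose C1 ketone is attacked by the C5 hydroxyl in a 6-exo-trig hemiketalisation; this forms the C1–O bond and the 2H-pyran-3(6H)-one ring, and the cyclic hemiketal is the thermodynamic sink. The closest known reaction type is the Achmatowicz rearrangement of furfuryl alcohols run by anodic methoxylation and hydrolysis. No permanent stereocentre is created: C5 is carried through unchanged because the medium is buffered or acidic and never basic, and the hemiketal carbon equilibrates towards the anomer with axial hydroxyl and equatorial alkenyl group before it is erased in step 8. The selectivity needed is oxidation of the furan without loss of the C9=C10 alkene, which is conjugated with the ring and so belongs to the same electrophore; methanol should add 2,5 across the ring because the positive charge is best stabilised at the oxygen-flanked α-carbons, and the charge passed is limited at low temperature so that neither the alkene nor the product enone is oxidised further. The silyl ethers lie above the working potential, 2,6-lutidine keeps the anolyte from turning acidic, and only the C5 hydroxyl can close a six-membered ring because O6 and O14 are silylated.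

Step 8
Reactants: 12 (2R,6R)-2-{[(TBS)oxy]methyl}-6-{3-[(TBDPS)oxy]prop-1-en-2-yl}-6-hydroxy-2H-pyran-3(6H)-one
Product: 13 (2R,6R)-2-{[(TBS)oxy]methyl}-6-{3-[(TBDPS)oxy]prop-1-en-2-yl}-2H-pyran-3(6H)-one (2,6-cis)
Conditions: Et3SiH, CF3CO2H, CH2Cl2, −40 °C
Reagents that add atoms: none
Why: Kishi-type ionic reduction of a hemiketal. Acid ionises C1 to the ring oxocarbenium ion and the silane delivers hydride axially, on the face that leaves both carbon substituents pseudo-equatorial, so C1–H ends cis to C5–H. Hydride is expected at C1, the site of highest positive charge, and not at C9.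

Step 9
Reactants: 13 (2R,6R)-2-{[(TBS)oxy]methyl}-6-{3-[(TBDPS)oxy]prop-1-en-2-yl}-2H-pyran-3(6H)-one
Product: 14 (2R,6R)-2-{[(TBS)oxy]methyl}-6-{3-[(TBDPS)oxy]prop-1-en-2-yl}dihydro-2H-pyran-3(4H)-one
Conditions: Stryker's reagent [(Ph3P)CuH]6, toluene, H2O (5 equiv), rt
Reagents that add atoms: none
Why: Copper hydride conjugate reduction. Hydride adds to C2 of the enone and water protonates the copper enolate at C3. The unactivated 1,1-disubstituted alkene and the silyl ethers are inert, and the enolate carbon has no β-leaving group.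

Step 10
Reactants: 14 (2R,6R)-2-{[(TBS)oxy]methyl}-6-{3-[(TBDPS)oxy]prop-1-en-2-yl}dihydro-2H-pyran-3(4H)-one
Product: 15 (3R,4R,6R)-4-{[(TBS)oxy]methyl}-6-{3-[(TBDPS)oxy]prop-1-en-2-yl}-1,5-dioxaspiro[2.5]octane
Conditions: Me3S+ I−, n-BuLi, THF, −10 °C; then 14, −78 to 0 °C
Reagents that add atoms: trimethylsulfonium iodide, C[S+](C)C.[I-]
Why: Corey–Chaykovsky epoxidation. The sulfonium methylide adds irreversibly and axially to the chair ketone (both ring substituents equatorial, axial attack favoured in 3-oxanones), and the alkoxide then displaces dimethyl sulfide. C15 therefore ends axial and the epoxide oxygen equatorial, trans to C6, which is the (R) configuration at C4.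

Step 11
Reactants: 15 (3R,4R,6R)-4-{[(TBS)oxy]methyl}-6-{3-[(TBDPS)oxy]prop-1-en-2-yl}-1,5-dioxaspiro[2.5]octane
Product: 16 [(3R,4R,6R)-6-{3-[(TBDPS)oxy]prop-1-en-2-yl}-1,5-dioxaspiro[2.5]octan-4-yl]methanol
Conditions: HF·pyridine, pyridine, THF, 0 °C
Reagents that add atoms: none
Why: Selective desilylation. A primary TBS ether is cleaved by buffered HF·pyridine much faster than a primary TBDPS ether, and the excess pyridine protects the epoxide from acid.

Step 12
Reactants: 16 [(3R,4R,6R)-6-{3-[(TBDPS)oxy]prop-1-en-2-yl}-1,5-dioxaspiro[2.5]octan-4-yl]methanol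
Product: 17 (3R,4S,6R)-6-{3-[(TBDPS)oxy]prop-1-en-2-yl}-1,5-dioxaspiro[2.5]octane-4-carbaldehyde
Conditions: Dess–Martin periodinane, NaHCO3, CH2Cl2, 0 °C to rt
Reagents that add atoms: none
Why: Dess–Martin oxidation under buffered conditions that do not epimerise the α-alkoxy aldehyde. The aldehyde is used directly; the descriptor at the ring carbon changes only because the formyl group now outranks the spiro carbon.

Step 13
Reactants: 18 4-tert-butoxy-4-oxobutanoic acid; 19 (4S)-4-benzyl-1,3-oxazolidin-2-one
Product: 21 tert-butyl 4-[(4S)-4-benzyl-2-oxo-1,3-oxazolidin-3-yl]-4-oxobutanoate, via pivalic mixed anhydride 20 (not isolated)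
Conditions: t-BuCOCl, Et3N, THF, −20 °C; then 19, LiCl, rt
Reagents that add atoms: pivaloyl chloride, CC(C)(C)C(Cl)=O (its atoms stay in 20 only)
Why: N-Acylation of the oxazolidinone through a mixed anhydride with LiCl and amine activation, which avoids a strong base. The oxazolidinone attacks the less hindered succinyl carbonyl of 20.

Step 14
Reactants: 21 tert-butyl 4-[(4S)-4-benzyl-2-oxo-1,3-oxazolidin-3-yl]-4-oxobutanoate; 17 (3R,4S,6R)-6-{3-[(TBDPS)oxy]prop-1-en-2-yl}-1,5-dioxaspiro[2.5]octane-4-carbaldehyde
Product: 23 tert-butyl (3S,4S)-3-{[(4S)-4-benzyl-2-oxo-1,3-oxazolidin-3-yl]carbonyl}-4-hydroxy-4-[(3R,4R,6R)-6-{3-[(TBDPS)oxy]prop-1-en-2-yl}-1,5-dioxaspiro[2.5]octan-4-yl]butanoate, via (Z)-boron enolate 22 (not isolated)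
Conditions: n-Bu2BOTf, i-Pr2NEt, CH2Cl2, −78 to 0 °C; then 17, −78 to 0 °C; pH 7 buffer, MeOH, H2O2, 0 °C
Reagents that add atoms: dibutylboron triflate, CCCCB(CCCC)OS(=O)(=O)C(F)(F)F (its Bu2B group stays in 22 only)
Why: Evans syn-aldol reaction. The imide is enolised selectively to the (Z)-boron enolate, and the chair transition state with the dipole-minimised (S)-auxiliary gives the C6–C7 syn adduct with C6 and C7 as in the target. The pairing is mismatched with the aldehyde, which prefers the C5–O/C6–O anti product, so the auxiliary is relied on to dominate; the boron reagent is consumed in the enolate before the epoxide-bearing aldehyde is added.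

Step 15
Reactants: 23 tert-butyl (3S,4S)-3-{[(4S)-4-benzyl-2-oxo-1,3-oxazolidin-3-yl]carbonyl}-4-hydroxy-4-[(3R,4R,6R)-6-{3-[(TBDPS)oxy]prop-1-en-2-yl}-1,5-dioxaspiro[2.5]octan-4-yl]butanoate
Product: 25 (2S)-4-tert-butoxy-2-{(S)-hydroxy[(3R,4R,6R)-6-{3-[(TBDPS)oxy]prop-1-en-2-yl}-1,5-dioxaspiro[2.5]octan-4-yl]methyl}-4-oxobutanoic acid, via peroxy acid 24 (not isolated)
Conditions: LiOH, H2O2, THF/H2O, 0 °C; then aq. Na2SO3; NaHSO4 to pH 4
Reagents that add atoms: hydrogen peroxide, OO (one oxygen remains in 25)
Why: Hydroperoxide cleavage of the N-acyl oxazolidinone. The hydroperoxide anion attacks the exocyclic imide carbonyl selectively and sulfite reduces the peracid. The tert-butyl ester and the epoxide should survive at 0 °C, and the auxiliary is recovered.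

Step 16
Reactants: 25 (2S)-4-tert-butoxy-2-{(S)-hydroxy[(3R,4R,6R)-6-{3-[(TBDPS)oxy]prop-1-en-2-yl}-1,5-dioxaspiro[2.5]octan-4-yl]methyl}-4-oxobutanoic acid
Product: 26 tert-butyl (3S,4S)-4-hydroxy-3-[methoxy(methyl)carbamoyl]-4-[(3R,4R,6R)-6-{3-[(TBDPS)oxy]prop-1-en-2-yl}-1,5-dioxaspiro[2.5]octan-4-yl]butanoate
Conditions: MeNHOMe·HCl, EDC·HCl, HOBt, N-methylmorpholine, CH2Cl2, 0 °C to rt
Reagents that add atoms: N,O-dimethylhydroxylamine hydrochloride, CNOC.Cl
Why: Carbodiimide amide coupling. It needs no Lewis acid, so the epoxide is not exposed to aluminium amides, and the β-hydroxyl does not require protection.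

Step 17
Reactants: 26 tert-butyl (3S,4S)-4-hydroxy-3-[methoxy(methyl)carbamoyl]-4-[(3R,4R,6R)-6-{3-[(TBDPS)oxy]prop-1-en-2-yl}-1,5-dioxaspiro[2.5]octan-4-yl]butanoate
Product: 27 tert-butyl (3S)-3-{(S)-hydroxy[(3R,4R,6R)-6-{3-[(TBDPS)oxy]prop-1-en-2-yl}-1,5-dioxaspiro[2.5]octan-4-yl]methyl}-4-oxohex-5-enoate
Conditions: CH2=CHMgBr (3.5 equiv), THF, −78 to −20 °C; inverse quench into cold aq. NH4Cl
Reagents that add atoms: vinylmagnesium bromide, C=C[Mg]Br
Why: Weinreb ketone synthesis. The first equivalent deprotonates the hydroxyl and the chelated tetrahedral adduct prevents over-addition. The tert-butyl ester and the epoxide are inert at low temperature, and the inverse quench keeps the released amine from adding to the vinyl ketone.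

Step 18
Reactants: 27 tert-butyl (3S)-3-{(S)-hydroxy[(3R,4R,6R)-6-{3-[(TBDPS)oxy]prop-1-en-2-yl}-1,5-dioxaspiro[2.5]octan-4-yl]methyl}-4-oxohex-5-enoate
Product: 28 tert-butyl (3R,4R)-4-hydroxy-3-{(S)-(propanoyloxy)[(3R,4R,6R)-6-{3-[(TBDPS)oxy]prop-1-en-2-yl}-1,5-dioxaspiro[2.5]octan-4-yl]methyl}hex-5-enoate
Conditions: SmI2 (0.3 equiv), EtCHO (6 equiv), THF, −10 °C
Reagents that add atoms: propanal, CCC=O
Why: Evans–Tishchenko reduction. Propanal oxidises the divalent samarium to the trivalent alkoxide catalyst, and the samarium-bound hemiacetal on O6 passes its hydride to the C8 carbonyl through a chair-like six-membered transition state. This sets C8 (R), anti to C6–O, keeps the vinyl group (1,2-delivery), and leaves O6 acylated and O8 free, which distinguishes the two oxygens.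

Step 19
Reactants: 28 tert-butyl (3R,4R)-4-hydroxy-3-{(S)-(propanoyloxy)[(3R,4R,6R)-6-{3-[(TBDPS)oxy]prop-1-en-2-yl}-1,5-dioxaspiro[2.5]octan-4-yl]methyl}hex-5-enoate
Product: 29 tert-butyl (3S,4R)-4-[(TBS)oxy]-3-{(S)-(propanoyloxy)[(3R,4R,6R)-6-{3-[(TBDPS)oxy]prop-1-en-2-yl}-1,5-dioxaspiro[2.5]octan-4-yl]methyl}hex-5-enoate
Conditions: TBSOTf, 2,6-lutidine, CH2Cl2, −78 °C
Reagents that add atoms: tert-butyldimethylsilyl triflate, CC(C)(C)[Si](C)(C)OS(=O)(=O)C(F)(F)F
Why: Silylation of the hindered secondary allylic alcohol, run cold and at once so that the propanoate does not migrate from O6 to O8. The descriptor at C7 changes only because of CIP priorities.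

Step 20
Reactants: 29 tert-butyl (3S,4R)-4-[(TBS)oxy]-3-{(S)-(propanoyloxy)[(3R,4R,6R)-6-{3-[(TBDPS)oxy]prop-1-en-2-yl}-1,5-dioxaspiro[2.5]octan-4-yl]methyl}hex-5-enoate
Product: 31 (4S,5S)-4-{(1R)-1-[(TBS)oxy]prop-2-en-1-yl}-5-[(3R,4R,6R)-6-{3-[(TBDPS)oxy]prop-1-en-2-yl}-1,5-dioxaspiro[2.5]octan-4-yl]dihydrofuran-2(3H)-one, via hydroxy ester 30 (not isolated)
Conditions: K2CO3, MeOH, 0 °C to 40 °C
Reagents that add atoms: none
Why: Methanolysis of the propanoate followed by base-mediated lactonisation. The freed C6 alkoxide attacks the tert-butyl ester in a 5-exo-trig closure to give the trans-disubstituted γ-lactone. Because O8 is silylated, only the 12,6-lactone can form.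

Step 21
Reactants: 31 (4S,5S)-4-{(1R)-1-[(TBS)oxy]prop-2-en-1-yl}-5-[(3R,4R,6R)-6-{3-[(TBDPS)oxy]prop-1-en-2-yl}-1,5-dioxaspiro[2.5]octan-4-yl]dihydrofuran-2(3H)-one
Product: 32 (1R,4R,5R,6S,7S,8R)-8-[(TBS)oxy]-14-[(TBDPS)oxy]-1,5:4,15-diepoxygermacr-9-en-12,6-olide (ring-cis C9=C10)
Conditions: second-generation Grubbs catalyst (H2IMes)(PCy3)Cl2Ru=CHPh (10 mol %), toluene (1 mM), 80 °C
Reagents that add atoms: none
Why: Ring-closing metathesis. The catalyst loads at the monosubstituted vinyl group and closes onto the 1,1-disubstituted alkene at C10. The eight-membered oxacycle can only hold the ring-cis trisubstituted alkene, and high dilution with loss of ethene drives closure.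

Step 22
Reactants: 32 (1R,4R,5R,6S,7S,8R)-8-[(TBS)oxy]-14-[(TBDPS)oxy]-1,5:4,15-diepoxygermacr-9-en-12,6-olide
Product: 36 (1R,4R,5R,6S,7S,8R)-8-[(TBS)oxy]-14-[(TBDPS)oxy]-1,5:4,15-diepoxygermacra-9,11(13)-dien-12,6-olide, via lithium enolate 33 (not isolated), via Mannich base 34 (not isolated), via trimethylammonium iodide 35 (not isolated)
Conditions: LiN(i-Pr)2, THF, −78 °C; CH2=NMe2+ I−, −78 °C to rt; MeI, MeOH, rt; aq. NaHCO3, CH2Cl2, rt
Reagents that add atoms: Eschenmoser's salt, C=[N+](C)C.[I-]; lithium diisopropylamide, [Li]N(C(C)C)C(C)C (lithium in 33 only); iodomethane, CI (methyl in 35 only)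
Why: α-Methylenation of a lactone by Mannich reaction of its enolate, N-methylation and Hofmann-type elimination. C11 is the only acidic position and the enolate has no β-leaving group. No stereocentre is made; the C11 centre of 34 and 35 is lost on elimination.

Step 23
Reactants: 36 (1R,4R,5R,6S,7S,8R)-8-[(TBS)oxy]-14-[(TBDPS)oxy]-1,5:4,15-diepoxygermacra-9,11(13)-dien-12,6-olide
Product: 37 (1R,4R,5R,6S,7R,8R)-8,14-dihydroxy-1,5:4,15-diepoxygermacra-9,11(13)-dien-12,6-olide
Conditions: HF·pyridine, pyridine, THF, 0 °C to rt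
Reagents that add atoms: none
Why: Fluoride cleavage of both silyl ethers. The buffered, weakly acidic medium avoids a free C8 alkoxide, so the lactone should not migrate and the α-methylene lactone should not suffer conjugate addition.

Step 24
Reactants: 37 (1R,4R,5R,6S,7R,8R)-8,14-dihydroxy-1,5:4,15-diepoxygermacra-9,11(13)-dien-12,6-olide
Product: 38 (1R,4R,5R,6S,7R,8R)-8-hydroxy-14-oxo-1,5:4,15-diepoxygermacra-9,11(13)-dien-12,6-olide
Conditions: TEMPO (10 mol %), PhI(OAc)2, CH2Cl2, rt
Reagents that add atoms: none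
Why: Oxoammonium (TEMPO) oxidation, which is selective for the primary allylic alcohol over the hindered secondary C8 carbinol and stops at the aldehyde. The alkene geometry is locked by the ring.

Step 25
Reactants: 38 (1R,4R,5R,6S,7R,8R)-8-hydroxy-14-oxo-1,5:4,15-diepoxygermacra-9,11(13)-dien-12,6-olide
Product: 39 (1R,4R,5R,6S,7R,8R)-14-oxo-1,5:4,15-diepoxy-12,6-olidogermacra-9,11(13)-dien-8-yl 2-methylprop-2-enoate (CNP0257628.1)
Conditions: methacrylic anhydride, Et3N, DMAP (cat.), CH2Cl2, 0 °C
Reagents that add atoms: methacrylic anhydride, CC(=C)C(=O)OC(=O)C(C)=C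
Why: DMAP-catalysed acyl transfer to the secondary allylic alcohol. The mild base and low temperature are meant to avoid lactone migration and conjugate addition to the three acceptors; no stereocentre is touched.

## Compound list

1 | furan-2-boronic acid | OB(O)c1ccco1 | starting material
2 | 2-bromoprop-2-en-1-ol | OCC(Br)=C | starting material
3 | 2-(furan-2-yl)prop-2-en-1-ol | C=C(CO)c1ccco1 | intermediate
4 | tert-butyl{[2-(furan-2-yl)prop-2-en-1-yl]oxy}diphenylsilane | C=C(CO[Si](c1ccccc1)(c1ccccc1)C(C)(C)C)c1ccco1 | intermediate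
5 | ethyl glycolate | OCC(=O)OCC | starting material
6 | ethyl 2-[(tert-butyldimethylsilyl)oxy]acetate | CCOC(=O)CO[Si](C)(C)C(C)(C)C | intermediate
7 | 2-[(tert-butyldimethylsilyl)oxy]-N-methoxy-N-methylacetamide | CON(C)C(=O)CO[Si](C)(C)C(C)(C)C | intermediate
8 | {5-[3-[(TBDPS)oxy]prop-1-en-2-yl]furan-2-yl}lithium | [Li]c1ccc(o1)C(=C)CO[Si](c1ccccc1)(c1ccccc1)C(C)(C)C | intermediate
9 | 2-[(TBS)oxy]-1-{5-[3-[(TBDPS)oxy]prop-1-en-2-yl]furan-2-yl}ethan-1-one | C=C(CO[Si](c1ccccc1)(c1ccccc1)C(C)(C)C)c1ccc(o1)C(=O)CO[Si](C)(C)C(C)(C)C | intermediate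
10 | (1R)-2-[(TBS)oxy]-1-{5-[3-[(TBDPS)oxy]prop-1-en-2-yl]furan-2-yl}ethan-1-ol | C=C(CO[Si](c1ccccc1)(c1ccccc1)C(C)(C)C)c1ccc(o1)[C@H](O)CO[Si](C)(C)C(C)(C)C | intermediate
11 | (1R)-2-[(TBS)oxy]-1-{5-[3-[(TBDPS)oxy]prop-1-en-2-yl]-2,5-dimethoxy-2,5-dihydrofuran-2-yl}ethan-1-ol (acetal diastereomers) | C=C(CO[Si](c1ccccc1)(c1ccccc1)C(C)(C)C)C1(OC)C=CC(OC)(O1)[C@H](O)CO[Si](C)(C)C(C)(C)C | intermediate
12 | (2R,6R)-2-{[(TBS)oxy]methyl}-6-{3-[(TBDPS)oxy]prop-1-en-2-yl}-6-hydroxy-2H-pyran-3(6H)-one | C=C(CO[Si](c1ccccc1)(c1ccccc1)C(C)(C)C)[C@@]1(O)C=CC(=O)[C@@H](CO[Si](C)(C)C(C)(C)C)O1 | intermediate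
13 | (2R,6R)-2-{[(TBS)oxy]methyl}-6-{3-[(TBDPS)oxy]prop-1-en-2-yl}-2H-pyran-3(6H)-one | C=C(CO[Si](c1ccccc1)(c1ccccc1)C(C)(C)C)[C@H]1C=CC(=O)[C@@H](CO[Si](C)(C)C(C)(C)C)O1 | intermediate
14 | (2R,6R)-2-{[(TBS)oxy]methyl}-6-{3-[(TBDPS)oxy]prop-1-en-2-yl}dihydro-2H-pyran-3(4H)-one | C=C(CO[Si](c1ccccc1)(c1ccccc1)C(C)(C)C)[C@H]1CCC(=O)[C@@H](CO[Si](C)(C)C(C)(C)C)O1 | intermediate
15 | (3R,4R,6R)-4-{[(TBS)oxy]methyl}-6-{3-[(TBDPS)oxy]prop-1-en-2-yl}-1,5-dioxaspiro[2.5]octane | C=C(CO[Si](c1ccccc1)(c1ccccc1)C(C)(C)C)[C@H]1CC[C@@]2(CO2)[C@@H](CO[Si](C)(C)C(C)(C)C)O1 | intermediate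
16 | [(3R,4R,6R)-6-{3-[(TBDPS)oxy]prop-1-en-2-yl}-1,5-dioxaspiro[2.5]octan-4-yl]methanol | C=C(CO[Si](c1ccccc1)(c1ccccc1)C(C)(C)C)[C@H]1CC[C@@]2(CO2)[C@@H](CO)O1 | intermediate
17 | (3R,4S,6R)-6-{3-[(TBDPS)oxy]prop-1-en-2-yl}-1,5-dioxaspiro[2.5]octane-4-carbaldehyde | C=C(CO[Si](c1ccccc1)(c1ccccc1)C(C)(C)C)[C@H]1CC[C@@]2(CO2)[C@@H](C=O)O1 | intermediate
18 | 4-tert-butoxy-4-oxobutanoic acid | CC(C)(C)OC(=O)CCC(=O)O | starting material
19 | (4S)-4-benzyl-1,3-oxazolidin-2-one | O=C1N[C@@H](Cc2ccccc2)CO1 | starting material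
20 | 4-tert-butoxy-4-oxobutanoic pivalic anhydride | CC(C)(C)OC(=O)CCC(=O)OC(=O)C(C)(C)C | intermediate
21 | tert-butyl 4-[(4S)-4-benzyl-2-oxo-1,3-oxazolidin-3-yl]-4-oxobutanoate | CC(C)(C)OC(=O)CCC(=O)N1C(=O)OC[C@@H]1Cc1ccccc1 | intermediate
22 | (Z)-dibutylboron enolate of 21 | CCCCB(CCCC)O/C(=C\CC(=O)OC(C)(C)C)N1C(=O)OC[C@@H]1Cc1ccccc1 | intermediate
23 | tert-butyl (3S,4S)-3-{[(4S)-4-benzyl-2-oxo-1,3-oxazolidin-3-yl]carbonyl}-4-hydroxy-4-[(3R,4R,6R)-6-{3-[(TBDPS)oxy]prop-1-en-2-yl}-1,5-dioxaspiro[2.5]octan-4-yl]butanoate | C=C(CO[Si](c1ccccc1)(c1ccccc1)C(C)(C)C)[C@H]1CC[C@@]2(CO2)[C@H](O1)[C@@H](O)[C@H](CC(=O)OC(C)(C)C)C(=O)N1C(=O)OC[C@@H]1Cc1ccccc1 | intermediate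
24 | (2S)-4-tert-butoxy-2-{(S)-hydroxy[(3R,4R,6R)-6-{3-[(TBDPS)oxy]prop-1-en-2-yl}-1,5-dioxaspiro[2.5]octan-4-yl]methyl}-4-oxobutaneperoxoic acid | C=C(CO[Si](c1ccccc1)(c1ccccc1)C(C)(C)C)[C@H]1CC[C@@]2(CO2)[C@H](O1)[C@@H](O)[C@H](CC(=O)OC(C)(C)C)C(=O)OO | intermediate
25 | (2S)-4-tert-butoxy-2-{(S)-hydroxy[(3R,4R,6R)-6-{3-[(TBDPS)oxy]prop-1-en-2-yl}-1,5-dioxaspiro[2.5]octan-4-yl]methyl}-4-oxobutanoic acid | C=C(CO[Si](c1ccccc1)(c1ccccc1)C(C)(C)C)[C@H]1CC[C@@]2(CO2)[C@H](O1)[C@@H](O)[C@H](CC(=O)OC(C)(C)C)C(O)=O | intermediate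
26 | tert-butyl (3S,4S)-4-hydroxy-3-[methoxy(methyl)carbamoyl]-4-[(3R,4R,6R)-6-{3-[(TBDPS)oxy]prop-1-en-2-yl}-1,5-dioxaspiro[2.5]octan-4-yl]butanoate | C=C(CO[Si](c1ccccc1)(c1ccccc1)C(C)(C)C)[C@H]1CC[C@@]2(CO2)[C@H](O1)[C@@H](O)[C@H](CC(=O)OC(C)(C)C)C(=O)N(C)OC | intermediate
27 | tert-butyl (3S)-3-{(S)-hydroxy[(3R,4R,6R)-6-{3-[(TBDPS)oxy]prop-1-en-2-yl}-1,5-dioxaspiro[2.5]octan-4-yl]methyl}-4-oxohex-5-enoate | C=C(CO[Si](c1ccccc1)(c1ccccc1)C(C)(C)C)[C@H]1CC[C@@]2(CO2)[C@H](O1)[C@@H](O)[C@H](CC(=O)OC(C)(C)C)C(=O)C=C | intermediate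
28 | tert-butyl (3R,4R)-4-hydroxy-3-{(S)-(propanoyloxy)[(3R,4R,6R)-6-{3-[(TBDPS)oxy]prop-1-en-2-yl}-1,5-dioxaspiro[2.5]octan-4-yl]methyl}hex-5-enoate | C=C(CO[Si](c1ccccc1)(c1ccccc1)C(C)(C)C)[C@H]1CC[C@@]2(CO2)[C@H](O1)[C@@H](OC(=O)CC)[C@H](CC(=O)OC(C)(C)C)[C@H](O)C=C | intermediate
29 | tert-butyl (3S,4R)-4-[(TBS)oxy]-3-{(S)-(propanoyloxy)[(3R,4R,6R)-6-{3-[(TBDPS)oxy]prop-1-en-2-yl}-1,5-dioxaspiro[2.5]octan-4-yl]methyl}hex-5-enoate | C=C(CO[Si](c1ccccc1)(c1ccccc1)C(C)(C)C)[C@H]1CC[C@@]2(CO2)[C@H](O1)[C@@H](OC(=O)CC)[C@H](CC(=O)OC(C)(C)C)[C@H](O[Si](C)(C)C(C)(C)C)C=C | intermediate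
30 | tert-butyl (3S,4R)-4-[(TBS)oxy]-3-{(S)-hydroxy[(3R,4R,6R)-6-{3-[(TBDPS)oxy]prop-1-en-2-yl}-1,5-dioxaspiro[2.5]octan-4-yl]methyl}hex-5-enoate | C=C(CO[Si](c1ccccc1)(c1ccccc1)C(C)(C)C)[C@H]1CC[C@@]2(CO2)[C@H](O1)[C@@H](O)[C@H](CC(=O)OC(C)(C)C)[C@H](O[Si](C)(C)C(C)(C)C)C=C | intermediate
31 | (4S,5S)-4-{(1R)-1-[(TBS)oxy]prop-2-en-1-yl}-5-[(3R,4R,6R)-6-{3-[(TBDPS)oxy]prop-1-en-2-yl}-1,5-dioxaspiro[2.5]octan-4-yl]dihydrofuran-2(3H)-one | C=C(CO[Si](c1ccccc1)(c1ccccc1)C(C)(C)C)[C@H]1CC[C@@]2(CO2)[C@H](O1)[C@H]1OC(=O)C[C@@H]1[C@H](O[Si](C)(C)C(C)(C)C)C=C | intermediate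
32 | (1R,4R,5R,6S,7S,8R)-8-[(TBS)oxy]-14-[(TBDPS)oxy]-1,5:4,15-diepoxygermacr-9-en-12,6-olide | CC(C)(C)[Si](C)(C)O[C@@H]1/C=C(/CO[Si](c2ccccc2)(c2ccccc2)C(C)(C)C)[C@H]2CC[C@@]3(CO3)[C@H](O2)[C@H]2OC(=O)C[C@@H]21 | intermediate
33 | lithium enolate of 32 (C11=C12–OLi) | CC(C)(C)[Si](C)(C)O[C@@H]1/C=C(/CO[Si](c2ccccc2)(c2ccccc2)C(C)(C)C)[C@H]2CC[C@@]3(CO3)[C@H](O2)[C@H]2OC(O[Li])=C[C@@H]21 | intermediate
34 | 13-(dimethylamino) derivative of 32 (Mannich base, C11 epimers) | CC(C)(C)[Si](C)(C)O[C@@H]1/C=C(/CO[Si](c2ccccc2)(c2ccccc2)C(C)(C)C)[C@H]2CC[C@@]3(CO3)[C@H](O2)[C@H]2OC(=O)C(CN(C)C)[C@@H]21 | intermediate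
35 | 13-(trimethylammonio) derivative of 32, iodide | CC(C)(C)[Si](C)(C)O[C@@H]1/C=C(/CO[Si](c2ccccc2)(c2ccccc2)C(C)(C)C)[C@H]2CC[C@@]3(CO3)[C@H](O2)[C@H]2OC(=O)C(C[N+](C)(C)C)[C@@H]21.[I-] | intermediate
36 | (1R,4R,5R,6S,7S,8R)-8-[(TBS)oxy]-14-[(TBDPS)oxy]-1,5:4,15-diepoxygermacra-9,11(13)-dien-12,6-olide | CC(C)(C)[Si](C)(C)O[C@@H]1/C=C(/CO[Si](c2ccccc2)(c2ccccc2)C(C)(C)C)[C@H]2CC[C@@]3(CO3)[C@H](O2)[C@H]2OC(=O)C(=C)[C@@H]21 | intermediate
37 | (1R,4R,5R,6S,7R,8R)-8,14-dihydroxy-1,5:4,15-diepoxygermacra-9,11(13)-dien-12,6-olide | O[C@@H]1/C=C(/CO)[C@H]2CC[C@@]3(CO3)[C@H](O2)[C@H]2OC(=O)C(=C)[C@@H]21 | intermediate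
38 | (1R,4R,5R,6S,7R,8R)-8-hydroxy-14-oxo-1,5:4,15-diepoxygermacra-9,11(13)-dien-12,6-olide | O[C@@H]1/C=C(/C=O)[C@H]2CC[C@@]3(CO3)[C@H](O2)[C@H]2OC(=O)C(=C)[C@@H]21 | intermediate
39 | (1R,4R,5R,6S,7R,8R)-14-oxo-1,5:4,15-diepoxy-12,6-olidogermacra-9,11(13)-dien-8-yl 2-methylprop-2-enoate (CNP0257628.1) | C=C(C)C(=O)O[C@@H]1/C=C(/C=O)[C@H]2CC[C@@]3(CO3)[C@H](O2)[C@H]2OC(=O)C(=C)[C@@H]21 | target

## Step count and least certain steps

Total: 25 steps. Longest linear sequence: 22 steps (steps 1, 2, 5 to 12 and 14 to 25, starting from 1). Steps 3 and 4 (from 5) and step 13 (from 18 and 19) are side branches.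

**Step 7 (key step).** The C9=C10 alkene is conjugated with the furan, so the radical cation is shared with it. Methanol may add across the extended system (at C9 instead of C1), or the vinylfuran may be oxidised further or oligomerise. Acid hydrolysis may also loosen the primary TBS ether. The fallback replaces outer-sphere electron transfer by a hydroxyl-directed oxygen transfer: VO(acac)2 (catalytic) and t-BuOOH in CH2Cl2 at 0 °C. The vanadium peroxide bound to the C5 hydroxyl can reach only the neighbouring furan C3=C4 bond, and the resulting epoxide opens to the same enedione and closes to the hemiketal. It sets out from 10 and comes back at 12; it makes no new compound (F0).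

**Step 10.** The ylide is a strong base, so enolisation of 14 towards C5 may compete with addition and lead to loss of the C6 silyloxy group by β-elimination or to erosion of the axial preference. The fallback uses a non-basic carbenoid addition followed by a separate ring closure. It sets out from 14: chloroiodomethane and MeLi·LiBr in THF at −78 °C (carbenoid generated in the presence of the ketone) should add axially to give (2R,3S,6R)-3-(chloromethyl)-2-{[(TBS)oxy]methyl}-6-{3-[(TBDPS)oxy]prop-1-en-2-yl}oxan-3-ol F1. K2CO3 in MeOH then closes the chlorohydrin, and the route is rejoined at 15.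

**Step 14.** The pairing is mismatched: the α-alkoxy aldehyde 17 intrinsically prefers the C5–O/C6–O anti adduct, so facial control by the auxiliary may be eroded, and residual boron triflate may open the epoxide. The fallback changes the auxiliary class and the transition state to a chelated metal enolate, and shortens the sequence. It sets out from 18 and 17. Acid 18 is coupled (EDC·HCl, DMAP) with (4R)-4-benzyl-1,3-thiazolidine-2-thione to give tert-butyl 4-[(4R)-4-benzyl-2-thioxo-1,3-thiazolidin-3-yl]-4-oxobutanoate F2. Its divalent tin enolate (Sn(OTf)2, N-ethylpiperidine, CH2Cl2, −78 °C), in which the thiocarbonyl sulfur is bound to tin, should add to 17 with higher enolate facial bias to give the thiazolidinethione aldol adduct F3 with the same C6 and C7 configuration as 23. MeNHOMe·HCl and imidazole in CH2Cl2 then displace the auxiliary directly, and the route is rejoined at 26, bypassing 24 and 25.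

**Step 18.** The terminal vinyl ketone of 27 may be consumed by conjugate addition or by electron transfer from SmI2 before the hydride shift, and the propanoate of 28 may migrate between O6 and O8. The fallback separates the reduction from the differentiation of the two oxygens. It sets out from 27: Me4NBH(OAc)3 in MeCN/AcOH at −30 °C (Evans–Saksena reduction, hydride delivered from the boron bound to O6) should give tert-butyl (3R,4R)-4-hydroxy-3-{(S)-hydroxy[(3R,4R,6R)-6-{3-[(TBDPS)oxy]prop-1-en-2-yl}-1,5-dioxaspiro[2.5]octan-4-yl]methyl}hex-5-enoate F4. TBSCl and imidazole in DMF at 0 °C should then silylate the less hindered allylic C8 hydroxyl. The route is rejoined at 30, which is carried through the lactonisation conditions of step 20 to 31.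

**Step 21.** Closure onto the hindered 1,1-disubstituted alkene may be slower than intermolecular metathesis at the monosubstituted vinyl group, giving oligomers, and the trans-lactone may hold the two arms apart. The fallback moves the ring closure to an earlier, open-chain substrate with a free allylic hydroxyl, which is less constrained and more reactive at the vinyl group. It sets out from 28: the same catalyst in dilute toluene should give the bicyclic hydroxy propanoate F5 (eight-membered oxacycle closed, tert-butyl ester side chain, stereocentres as in 32). TBSOTf and 2,6-lutidine at −78 °C give its silyl ether F6, and K2CO3 in MeOH removes the propanoate and closes the lactone. The route is rejoined at 32.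

## Further compounds

F0 | step 7 | none | none
F1 | step 10 | (2R,3S,6R)-3-(chloromethyl)-2-{[(TBS)oxy]methyl}-6-{3-[(TBDPS)oxy]prop-1-en-2-yl}oxan-3-ol | C=C(CO[Si](c1ccccc1)(c1ccccc1)C(C)(C)C)[C@H]1CC[C@@](O)(CCl)[C@@H](CO[Si](C)(C)C(C)(C)C)O1
F2 | step 14 | tert-butyl 4-[(4R)-4-benzyl-2-thioxo-1,3-thiazolidin-3-yl]-4-oxobutanoate | CC(C)(C)OC(=O)CCC(=O)N1C(=S)SC[C@H]1Cc1ccccc1
F3 | step 14 | tert-butyl (3S,4S)-3-{[(4R)-4-benzyl-2-thioxo-1,3-thiazolidin-3-yl]carbonyl}-4-hydroxy-4-[(3R,4R,6R)-6-{3-[(TBDPS)oxy]prop-1-en-2-yl}-1,5-dioxaspiro[2.5]octan-4-yl]butanoate | C=C(CO[Si](c1ccccc1)(c1ccccc1)C(C)(C)C)[C@H]1CC[C@@]2(CO2)[C@H](O1)[C@@H](O)[C@H](CC(=O)OC(C)(C)C)C(=O)N1C(=S)SC[C@H]1Cc1ccccc1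
F4 | step 18 | tert-butyl (3R,4R)-4-hydroxy-3-{(S)-hydroxy[(3R,4R,6R)-6-{3-[(TBDPS)oxy]prop-1-en-2-yl}-1,5-dioxaspiro[2.5]octan-4-yl]methyl}hex-5-enoate | C=C(CO[Si](c1ccccc1)(c1ccccc1)C(C)(C)C)[C@H]1CC[C@@]2(CO2)[C@H](O1)[C@@H](O)[C@H](CC(=O)OC(C)(C)C)[C@H](O)C=C
F5 | step 21 | bicyclic ring-closed hydroxy propanoate from 28 (C8 hydroxyl free, C6 propanoate, C7 CH2CO2t-Bu) | O[C@@H]1/C=C(/CO[Si](c2ccccc2)(c2ccccc2)C(C)(C)C)[C@H]2CC[C@@]3(CO3)[C@H](O2)[C@@H](OC(=O)CC)[C@@H]1CC(=O)OC(C)(C)C
F6 | step 21 | 8-O-TBS ether of F5 | CC(C)(C)[Si](C)(C)O[C@@H]1/C=C(/CO[Si](c2ccccc2)(c2ccccc2)C(C)(C)C)[C@H]2CC[C@@]3(CO3)[C@H](O2)[C@@H](OC(=O)CC)[C@@H]1CC(=O)OC(C)(C)C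
A1 | alternative 1 | tricyclic C8 carbinol with C14 methyl and C4 methylene | O[C@@H]1/C=C(/C)[C@H]2CCC(=C)[C@H](O2)[C@H]2OC(=O)C(=C)[C@@H]21
A2 | alternative 1 | (Z)-iodoalkene aldehyde (C8–C9 seco precursor) | I/C=C(/C)[C@H]1CCC(=C)[C@H](O1)[C@H]1OC(=O)C(=C)[C@@H]1C=O
A3 | alternative 2 | tricyclic ether lactone with 8-O-triethylsilyl and 14-O-TBS groups | CC[Si](CC)(CC)O[C@@H]1/C=C(/CO[Si](C)(C)C(C)(C)C)[C@H]2CCC(=C)[C@H](O2)[C@H]2OC(=O)C(=C)[C@@H]21
A4 | alternative 2 | ten-membered cis-5,6-epoxy C1 alcohol with C12 methyl ester | CC[Si](CC)(CC)O[C@@H]1/C=C(/CO[Si](C)(C)C(C)(C)C)[C@H](O)CCC(=C)[C@H]2O[C@H]2[C@@H]1C(=C)C(=O)OC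
A5 | alternative 3 | oxa-bridged cyclodecenone with C4 ketone | CC(C)(C)[Si](C)(C)O[C@@H]1/C=C(/CO[Si](C)(C)C(C)(C)C)[C@H]2CCC(=O)[C@H](O2)[C@@H](OCc2ccc(OC)cc2)[C@@H]1C(=C)COCc1ccc(OC)cc1
A6 | alternative 3 | 2-oxabicyclo[3.3.1]non-3-ene C4 vinyl carbinol | C=C[C@]1(O)[C@@H]2OC=C(CO[Si](C)(C)C(C)(C)C)[C@H]1[C@@H](O[Si](C)(C)C(C)(C)C)[C@@H](C(=C)COCc1ccc(OC)cc1)[C@@H]2OCc1ccc(OC)cc1
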